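**Retrosynthetic overview**
1. Flemistrictin D (8) ⇒ prenylated dihydrochalcone 5: the C8–OH bond and the pyran O1–C2 bond are disconnected together (one-pot ortho-oxygenation, quinone-methide formation, oxa-6π ring closure).
2. 5 ⇒ uvangoletin 3 + prenyl bromide 4 (nuclear C-prenylation at C3').
3. 3 ⇒ 5-methoxyresorcinol 1 + 3-phenylpropanoic acid 2 (Friedel–Crafts acylation).
4. Ring order: the oxygenated benzene ring A and the phenyl ring are bought; the pyran ring is the only ring built, in the last step.

Assumption: Flemistrictin D has no stereocentre and is achiral, so "single enantiomer" is read as the compound exactly as drawn and no stereocontrol is needed. Primed locants refer to the oxygenated ring of the dihydrochalcones (C1' carries the ketone).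

**Step 1**
Reactants: 1 5-methoxyresorcinol; 2 3-phenylpropanoic acid
Product: 3 uvangoletin (1-(2,4-dihydroxy-6-methoxyphenyl)-3-phenylpropan-1-one)
Conditions: BF3·OEt2 (solvent), 85 °C, 3 h; then aq NaOAc, rt; chromatography
Reagents that add atoms: none
Why: Friedel–Crafts (Nencki-type) C-acylation of a phloroglucinol monoether, expected to favour the two equivalent positions para to one OH (flanked by OH and OMe) over the single position between the two OH groups, so 3 should be the major isomer and is separated from the symmetric one; no stereocentre is formed.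

**Step 2**
Reactants: 3 uvangoletin; 4 prenyl bromide
Product: 5 1-[2,4-dihydroxy-6-methoxy-3-(3-methylbut-2-en-1-yl)phenyl]-3-phenylpropan-1-one
Conditions: 10% aq KOH (2.2 equiv), 0 °C; 4 (1.1 equiv) dropwise, 0 °C → rt, 4 h; then 1 M HCl
Reagents that add atoms: none
Why: Direct nuclear prenylation (C-alkylation of an ambident phenolate): in aqueous KOH the substrate is a dianion whose carbon between the two phenoxide oxygens (C3') is the most nucleophilic site, and water solvation of the oxygens favours C- over O-alkylation by the soft allylic bromide; no stereocentre is formed.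

**Step 3**
Reactants: 5 1-[2,4-dihydroxy-6-methoxy-3-(3-methylbut-2-en-1-yl)phenyl]-3-phenylpropan-1-one
Product: 8 Flemistrictin D, via ortho-quinone 6 (not isolated), via vinyl ortho-quinone methide 7 (not isolated)
Conditions: IBX (1.0 equiv), degassed DMF (0.05 M), Ar, dark, 0 °C → rt, 2 h; then pyridine (10 equiv), 60 °C, 6 h; aq citric acid work-up
Reagents that add atoms: 2-iodoxybenzoic acid (IBX), OI1(=O)OC(=O)c2ccccc12
Why: Proposed new method: a one-pot ortho-oxygenative cycloisomerization in which IBX, bound through the only unchelated phenol (4'-OH), delivers oxygen to the single free ortho C–H (C5') to give ortho-quinone 6 (this makes the future C8–O bond and consumes all four oxidizing equivalents of the pentavalent iodine reagent), pyridine then shuttles a proton from the doubly activated benzylic/allylic CH2 to the C5' quinone oxygen to give vinyl ortho-quinone methide 7, and 7 closes by oxa-6π electrocyclization through its C4' carbonyl oxygen while the C2' hydroxyl stays hydrogen-bonded to the ketone, forming the O1–C2 bond and the pyran ring and re-aromatizing directly to the hydroquinone with no reduction step and no stereocentre; the closest known reaction types are the IBX ortho-oxygenation of phenols to ortho-quinones and the amine-mediated isomerization of 2-prenyl-1,4-benzoquinones to 6-hydroxy-2,2-dimethylchromenes, which have not been merged or shown on an ortho-quinone of an acylphloroglucinol.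

**Compound list**
1 | 5-methoxyresorcinol (5-methoxybenzene-1,3-diol) | COc1cc(O)cc(O)c1 | starting material
2 | 3-phenylpropanoic acid (hydrocinnamic acid) | OC(=O)CCc1ccccc1 | starting material
3 | uvangoletin, 1-(2,4-dihydroxy-6-methoxyphenyl)-3-phenylpropan-1-one | COc1cc(O)cc(O)c1C(=O)CCc1ccccc1 | intermediate
4 | prenyl bromide (1-bromo-3-methylbut-2-ene) | CC(C)=CCBr | starting material
5 | 1-[2,4-dihydroxy-6-methoxy-3-(3-methylbut-2-en-1-yl)phenyl]-3-phenylpropan-1-one | COc1cc(O)c(CC=C(C)C)c(O)c1C(=O)CCc1ccccc1 | intermediate
6 | ortho-quinone, 4-hydroxy-6-methoxy-3-(3-methylbut-2-en-1-yl)-5-(3-phenylpropanoyl)cyclohexa-3,5-diene-1,2-dione (not isolated) | COC1=C(C(=O)CCc2ccccc2)C(O)=C(CC=C(C)C)C(=O)C1=O | intermediate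
7 | vinyl ortho-quinone methide, (6Z)-2,5-dihydroxy-3-methoxy-6-(3-methylbut-2-en-1-ylidene)-4-(3-phenylpropanoyl)cyclohexa-2,4-dien-1-one, side chain syn to the ring carbonyl (not isolated) | COC1=C(O)C(=O)/C(=C\C=C(C)C)C(O)=C1C(=O)CCc1ccccc1 | intermediate
8 | Flemistrictin D, 1-(5,8-dihydroxy-7-methoxy-2,2-dimethyl-2H-chromen-6-yl)-3-phenylpropan-1-one (achiral) | COc1c(O)c2c(c(O)c1C(=O)CCc1ccccc1)C=CC(C)(C)O2 | target

**Step count**
Total steps: 3. Longest linear sequence: 3 (1 → 3 → 5 → 8).

**Three steps most likely to fail, with fallbacks**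

Step 3 (the proposed new cascade) is the main risk. The ketone-deactivated phenol may be oxygenated slowly, or IBX may attack the prenyl-bearing C3' instead of C5'. The hydroxyquinone may resist tautomerization once it is deprotonated, ring closure could occur through the wrong oxygen, and the hydroquinone product is easily oxidized further, hence exactly 1.0 equiv of IBX and exclusion of air. The fallback uses known chemistry, sets out from 5 and comes back at 8. DDQ (1.1 equiv, benzene, 80 °C) closes the pyran by the established dehydrogenative cyclization of ortho-prenylphenols through the free 4'-OH, giving 1-(5-hydroxy-7-methoxy-2,2-dimethyl-2H-chromen-6-yl)-3-phenylpropan-1-one F6. Elbs persulfate oxidation (K2S2O8, aq KOH, pyridine, 0 °C → rt) then places oxygen para to the 5-OH at C8, the only free ring position, as potassium 5-hydroxy-7-methoxy-2,2-dimethyl-6-(3-phenylpropanoyl)-2H-chromen-8-yl sulfate F7. Brief hydrolysis (1 M HCl, 60 °C) gives 8.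

Step 2 (direct C-prenylation) may give O-prenyl ether, the C5' isomer and bis-prenylated material, so the yield of 5 may be modest. The fallback sets out from 3 and comes back at 5, replacing direct C-alkylation by O-alkylation and a sigmatropic shift. 3-Chloro-3-methylbut-1-yne with K2CO3, KI and CuI (cat.) in acetone at 56 °C alkylates only the unchelated 4'-OH to give 1-{2-hydroxy-6-methoxy-4-[(2-methylbut-3-yn-2-yl)oxy]phenyl}-3-phenylpropan-1-one F4. Semihydrogenation (H2, Pd/CaCO3 poisoned with Pb(OAc)2, quinoline, EtOAc) gives 1-{2-hydroxy-6-methoxy-4-[(2-methylbut-3-en-2-yl)oxy]phenyl}-3-phenylpropan-1-one F5. Aromatic Claisen rearrangement (N,N-diethylaniline, 120 °C) then delivers the allyl terminus as a prenyl group to C3', the ortho position favoured by bond fixation from the chelated 2'-OH/ketone, giving 5.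

Step 1 (acylation regiochemistry) may give too much of the symmetric 2',6'-dihydroxy-4'-methoxy isomer or a difficult separation. The fallback sets out from 2 and comes back at 3, using a symmetric substrate so that no regiochemical choice arises. Acylation of phloroglucinol with 2 (BF3·OEt2, 85 °C) gives 1-(2,4,6-trihydroxyphenyl)-3-phenylpropan-1-one F1. MOMCl (1.0 equiv) with iPr2NEt in CH2Cl2 at 0 °C protects the most acidic, unchelated 4'-OH to give 1-[2,6-dihydroxy-4-(methoxymethoxy)phenyl]-3-phenylpropan-1-one F2. Me2SO4 (1.05 equiv) with K2CO3 in acetone methylates one of the two equivalent ortho-hydroxyls, the other staying chelated, to give 1-[2-hydroxy-6-methoxy-4-(methoxymethoxy)phenyl]-3-phenylpropan-1-one F3. HCl in MeOH at 50 °C removes the MOM group to give 3.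

**Further compounds**
F1 | step 1 | 1-(2,4,6-trihydroxyphenyl)-3-phenylpropan-1-one | O=C(CCc1ccccc1)c1c(O)cc(O)cc1O
F2 | step 1 | 1-[2,6-dihydroxy-4-(methoxymethoxy)phenyl]-3-phenylpropan-1-one | COCOc1cc(O)c(C(=O)CCc2ccccc2)c(O)c1
F3 | step 1 | 1-[2-hydroxy-6-methoxy-4-(methoxymethoxy)phenyl]-3-phenylpropan-1-one | COCOc1cc(O)c(C(=O)CCc2ccccc2)c(OC)c1
F4 | step 2 | 1-{2-hydroxy-6-methoxy-4-[(2-methylbut-3-yn-2-yl)oxy]phenyl}-3-phenylpropan-1-one | COc1cc(OC(C)(C)C#C)cc(O)c1C(=O)CCc1ccccc1
F5 | step 2 | 1-{2-hydroxy-6-methoxy-4-[(2-methylbut-3-en-2-yl)oxy]phenyl}-3-phenylpropan-1-one | COc1cc(OC(C)(C)C=C)cc(O)c1C(=O)CCc1ccccc1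
F6 | step 3 | 1-(5-hydroxy-7-methoxy-2,2-dimethyl-2H-chromen-6-yl)-3-phenylpropan-1-one | COc1cc2OC(C)(C)C=Cc2c(O)c1C(=O)CCc1ccccc1
F7 | step 3 | potassium 5-hydroxy-7-methoxy-2,2-dimethyl-6-(3-phenylpropanoyl)-2H-chromen-8-yl sulfate | COc1c(OS(=O)(=O)[O-])c2OC(C)(C)C=Cc2c(O)c1C(=O)CCc1ccccc1.[K+]
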